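**Strategy**

The plan rests on disconnecting both carbon–carbon bonds of C2 in ring C. Because C2 sits between C1' of ring B and C3 and has the oxidation level of a ketone carbon, carbon monoxide can play its part: a ring B aryl iodide supplies C1', the methyl group of a ring A acetophenone supplies C3, and palladium stitches CO between them. A single operation therefore makes C1'–C2 and C2–C3 and delivers the full C6–C3–C6 chain as a 1,3-diketone. The partners are 2-iodo-1,3,4,5-tetramethoxybenzene and 1-[2,3-dimethoxy-6-(methoxymethoxy)phenyl]ethan-1-one; the acetal hides the future O1 until acid releases it and closes ring C at O1–C2.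

Key step: step 4

Remark: flavone numbering is used throughout (O1, C2, C3, C4, C4a, C5–C8, C8a; ring B C1'–C6'). CO is taken from a cylinder. The target is achiral; intermediates 4 and 13 and fallback alcohol F5 are racemic and their stereocentres are lost again.

**Route**

Step 1
Reactants: 1 3,4-dimethoxyphenol
Product: 2 1,2-dimethoxy-4-(methoxymethoxy)benzene
Conditions: MOMCl, K2CO3, acetone, 0 °C to reflux
Reagents that add atoms: chloromethyl methyl ether, COCCl
Why: Williamson-type O-alkylation, in which the phenoxide formed with K2CO3 should displace chloride from the very reactive α-chloro ether, the phenol oxygen being the only nucleophilic site in 1.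

Step 2
Reactants: 2 1,2-dimethoxy-4-(methoxymethoxy)benzene
Product: 5 1-[2,3-dimethoxy-6-(methoxymethoxy)phenyl]ethan-1-one, via aryllithium 3 (not isolated), via tetrahedral lithium alkoxide 4 (not isolated)
Conditions: n-BuLi, THF, −20 to 0 °C; then MeC(O)N(OMe)Me, −78 °C to rt; aq NH4Cl
Reagents that add atoms: N-methoxy-N-methylacetamide, CC(=O)N(C)OC
Why: Directed ortho-metalation followed by a Weinreb ketone synthesis: the C3–H of 2 lies between the methoxymethoxy and methoxy oxygens, which both bind lithium, so deprotonation should occur there, and the aryllithium should add only once because the N-methoxy chelate 4 persists until the aqueous quench.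

Step 3
Reactants: 6 1,2,3,5-tetramethoxybenzene
Product: 7 2-iodo-1,3,4,5-tetramethoxybenzene
Conditions: NIS (1.05 equiv), TFA (cat.), MeCN, rt, dark
Reagents that add atoms: N-iodosuccinimide, O=C1CCC(=O)N1I
Why: Electrophilic aromatic iodination at one of the two equivalent free positions of 6, each activated by three methoxy groups, should stop at the mono-iodide with one equivalent of reagent because the first iodine slows a second substitution.

Step 4
Reactants: 5 1-[2,3-dimethoxy-6-(methoxymethoxy)phenyl]ethan-1-one (2.0 equiv), 7 2-iodo-1,3,4,5-tetramethoxybenzene (1.0 equiv), 8 carbon monoxide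
Product: 11 1-[2,3-dimethoxy-6-(methoxymethoxy)phenyl]-3-(2,3,4,6-tetramethoxyphenyl)propane-1,3-dione, via ketone sodium enolate 9 (not isolated), via diketone sodium enolate 10 (not isolated)
Conditions: 5, NaN(SiMe3)2 (2.0 equiv), THF, 0 °C to rt; then 7, Pd(dba)2 (5 mol %), 1,3-bis(diphenylphosphino)propane (DPPP, 5 mol %), CO (1 atm), THF, 80 °C, sealed vessel; aq NH4Cl
Reagents that add atoms: none
Why: Zerovalent palladium bearing DPPP should add oxidatively to the C–I bond of 7, CO should insert to give the 2,3,4,6-tetramethoxybenzoyl palladium iodide, and sodium enolate 9 should replace iodide and reductively eliminate through carbon, which creates C1'–C2 and C2–C3. The more acidic diketone should be deprotonated at once by the second equivalent of 9 (returned as recoverable 5) to the chelated enolate 10, which is too stabilised to be acylated again and is protonated on work-up. The closest known reaction type is the palladium-catalysed carbonylative α-arylation of aryl methyl ketones with aryl iodides under about one atmosphere of CO. No ring closes and no stereocentre is created. The step needs CO insertion to outrun direct α-arylation, and the two ortho methoxy groups of 7 should secure this because migration to the aroyl complex relieves crowding at palladium and a di-ortho-substituted aryl palladium enolate eliminates slowly. It also needs acylation at carbon and not at the enolate oxygen or the ring A oxygen, which the sodium-chelated enolate reacting through a carbon-bound palladium enolate and the methoxymethyl ether should ensure, while the twisted, doubly flanked carbonyl of 5 and its single enolisable methyl group rule out self-aldol addition and regiochemical ambiguity.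

Step 5
Reactants: 11 1-[2,3-dimethoxy-6-(methoxymethoxy)phenyl]-3-(2,3,4,6-tetramethoxyphenyl)propane-1,3-dione
Product: 14 5,6,2',3',4',6'-hexamethoxyflavone, via hydroxy diketone 12 (not isolated), via cyclic hemiketal 13 (not isolated)
Conditions: conc. HCl, MeOH, 65 °C
Reagents that add atoms: none
Why: Acid-catalysed acetal methanolysis should free phenol 12, whose oxygen adds to the ring B ketone (6-exo-trig) to give hemiketal 13, and acid-catalysed loss of water then forms the 4-pyranone, the classical cyclodehydration of 1-(2-hydroxyaryl)-1,3-diketones to flavones; methanol traps the methoxymethyl cation as volatile dimethoxymethane and the aryl methyl ethers should survive.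

**Compound list**

1 | 3,4-dimethoxyphenol | COc1ccc(O)cc1OC | starting material
2 | 1,2-dimethoxy-4-(methoxymethoxy)benzene | COCOc1ccc(OC)c(OC)c1 | intermediate
3 | [2,3-dimethoxy-6-(methoxymethoxy)phenyl]lithium | [Li]c1c(OCOC)ccc(OC)c1OC | intermediate
4 | lithium 1-[2,3-dimethoxy-6-(methoxymethoxy)phenyl]-1-[methoxy(methyl)amino]ethan-1-olate (racemic) | [Li+].CC([O-])(N(C)OC)c1c(OCOC)ccc(OC)c1OC | intermediate
5 | 1-[2,3-dimethoxy-6-(methoxymethoxy)phenyl]ethan-1-one | CC(=O)c1c(OCOC)ccc(OC)c1OC | intermediate
6 | 1,2,3,5-tetramethoxybenzene | COc1cc(OC)c(OC)c(OC)c1 | starting material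
7 | 2-iodo-1,3,4,5-tetramethoxybenzene | COc1cc(OC)c(I)c(OC)c1OC | intermediate
8 | carbon monoxide | [C-]#[O+] | starting material
9 | sodium 1-[2,3-dimethoxy-6-(methoxymethoxy)phenyl]ethen-1-olate | [Na+].[O-]C(=C)c1c(OCOC)ccc(OC)c1OC | intermediate
10 | sodium (1Z)-3-[2,3-dimethoxy-6-(methoxymethoxy)phenyl]-3-oxo-1-(2,3,4,6-tetramethoxyphenyl)prop-1-en-1-olate (drawn as the chelated form) | [Na+].[O-]/C(=C\C(=O)c1c(OCOC)ccc(OC)c1OC)c1c(OC)cc(OC)c(OC)c1OC | intermediate
11 | 1-[2,3-dimethoxy-6-(methoxymethoxy)phenyl]-3-(2,3,4,6-tetramethoxyphenyl)propane-1,3-dione | COCOc1ccc(OC)c(OC)c1C(=O)CC(=O)c1c(OC)cc(OC)c(OC)c1OC | intermediate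
12 | 1-(6-hydroxy-2,3-dimethoxyphenyl)-3-(2,3,4,6-tetramethoxyphenyl)propane-1,3-dione | Oc1ccc(OC)c(OC)c1C(=O)CC(=O)c1c(OC)cc(OC)c(OC)c1OC | intermediate
13 | 2-hydroxy-5,6-dimethoxy-2-(2,3,4,6-tetramethoxyphenyl)-2,3-dihydro-4H-chromen-4-one (racemic) | COc1cc(OC)c(C2(O)CC(=O)c3c(OC)c(OC)ccc3O2)c(OC)c1OC | intermediate
14 | 5,6,2',3',4',6'-hexamethoxyflavone, i.e. 5,6-dimethoxy-2-(2,3,4,6-tetramethoxyphenyl)-4H-chromen-4-one | COc1cc(OC)c(-c2cc(=O)c3c(OC)c(OC)ccc3o2)c(OC)c1OC | target

**Step count and risks**

Total step count: 5. Longest linear sequence: 4 steps (steps 1, 2, 4, 5); step 3 is a one-step branch.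

Steps most likely to fail:

Step 4. The crowded enolate may capture the aroyl palladium intermediate too slowly, so that hydrodeiodination, direct α-arylation or O-aroylation compete, or CO may saturate and stall the catalyst. The fallback builds the same two bonds in separate classical operations. It sets out from 7: iodine–lithium exchange (n-BuLi, THF, −78 °C) should give (2,3,4,6-tetramethoxyphenyl)lithium F1, which is quenched with CO2 and acidified to 2,3,4,6-tetramethoxybenzoic acid F2. Oxalyl chloride and catalytic DMF in CH2Cl2 should convert this into 2,3,4,6-tetramethoxybenzoyl chloride F3. Ketone 5 (two equivalents) is deprotonated with LiN(SiMe3)2 in THF at −78 °C to lithium 1-[2,3-dimethoxy-6-(methoxymethoxy)phenyl]ethen-1-olate F4, and F3 is added. Claisen-type C-acylation, with the second equivalent of enolate taking up the acidic proton of the product, should return to the route at diketone 11 after aqueous NH4Cl.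

Step 2. The aryllithium may be quenched by proton transfer from the acetyl group of the amide, or may add sluggishly because of its two flanking substituents, so that 2 is returned. The fallback sets out from 2: the same aryllithium 3 is trapped with acetaldehyde (THF, −78 °C), a faster electrophile, to give racemic 1-[2,3-dimethoxy-6-(methoxymethoxy)phenyl]ethan-1-ol F5. Dess–Martin periodinane (NaHCO3, CH2Cl2, rt) should then oxidise it to ketone 5, where the route resumes.

Step 5. Ring closure may stall at the hemiketal because the 2',6'-dimethoxyaryl group shields C2, methanol may cleave the diketone by retro-Claisen attack, or the methoxymethyl cation may alkylate C3 or the electron-rich C5' position. The fallback separates unmasking from ring closure. It sets out from 11: ZnBr2 and propane-1-thiol in CH2Cl2 at 0 °C should remove the acetal with the thiol as cation trap, giving the mixture of 12 and 13 already listed. This mixture is isolated and dehydrated in a non-nucleophilic medium, catalytic H2SO4 in acetic acid at 90 °C, to reach 14. This fallback makes no compound outside the list (F0).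

**Further compounds**

F1 | step 4 | (2,3,4,6-tetramethoxyphenyl)lithium | [Li]c1c(OC)cc(OC)c(OC)c1OC
F2 | step 4 | 2,3,4,6-tetramethoxybenzoic acid | COc1cc(OC)c(C(=O)O)c(OC)c1OC
F3 | step 4 | 2,3,4,6-tetramethoxybenzoyl chloride | COc1cc(OC)c(C(=O)Cl)c(OC)c1OC
F4 | step 4 | lithium 1-[2,3-dimethoxy-6-(methoxymethoxy)phenyl]ethen-1-olate | [Li+].[O-]C(=C)c1c(OCOC)ccc(OC)c1OC
F5 | step 2 | 1-[2,3-dimethoxy-6-(methoxymethoxy)phenyl]ethan-1-ol (racemic) | CC(O)c1c(OCOC)ccc(OC)c1OC
F0 | step 5 | none | none
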